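**Retrosynthetic overview**

1. Target ⇒ C8 ester by late Steglich esterification of a lactone alcohol; C11 methyl ⇒ conjugate reduction and epimerisation of an α-methylene lactone.
2. Key disconnection C6–C7: the ten-membered carbocycle and the cis-γ-lactone arise together by zinc-mediated ring contraction of a 12-membered macrolide (C12 esterified to O15) that carries an allylic bromide and a pendant enal.
3. Macrolide ⇒ ring-closing metathesis (C7=C11) of an open-chain 2-(bromomethyl)acrylate ester.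
4. Open chain ⇒ alkyl bromide + propargyl alcohol + DMF + 2-(bromomethyl)acryloyl chloride (anti-carbomagnesiation sets Z C4=C5); bromide ⇒ (R)-vinyloxirane + acetylide + AlMe3 + oxirane (carboalumination sets E C1=C10, the epoxide supplies C8).
5. Ring order: 12-membered lactone first, then ten-membered carbocycle and five-membered lactone in one step.

Assumption: 1 is bought enantiopure; C-locants in the Why lines are germacrane locants of the target (C6–O–C12 lactone, C8 ester, C13 α-methyl, C14 ring methyl, C15 hydroxymethyl).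

**Step 1**
Reactants: 1 (2R)-2-ethenyloxirane
Product: 2 (3S)-hex-1-en-5-yn-3-ol
Conditions: LiC≡CH·H2NCH2CH2NH2, DMSO, 0 → 23 °C
Reagents that add atoms: lithium acetylide ethylenediamine complex ([Li]C#C.NCCN)
Why: SN2 epoxide alkynylation at the unsubstituted carbon leaves the C8 stereocentre of 1 untouched, so it is carried over as (S).

**Step 2**
Reactants: 2 (3S)-hex-1-en-5-yn-3-ol
Product: 3 tert-butyl{[(3S)-hex-1-en-5-yn-3-yl]oxy}dimethylsilane
Conditions: TBSCl, imidazole, DMF, 23 °C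
Reagents that add atoms: tert-butyldimethylsilyl chloride (CC(C)(C)[Si](C)(C)Cl)
Why: Silyl ether protection of the secondary alcohol masks O8 for the organometallic steps.

**Step 3**
Reactants: 3 tert-butyl{[(3S)-hex-1-en-5-yn-3-yl]oxy}dimethylsilane
Product: 6 (3E,6S)-6-[(tert-butyldimethylsilyl)oxy]-4-methylocta-3,7-dien-1-ol, via alkenylalane 4 (not isolated), via lithium alanate 5 (not isolated)
Conditions: AlMe3, Cp2ZrCl2 (0.25 equiv), CH2Cl2, 0 → 23 °C; then n-BuLi, THF/hexane, −78 °C; then oxirane, −78 → 0 °C; aq. potassium sodium tartrate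
Reagents that add atoms: trimethylaluminium (C[Al](C)C); oxirane (C1CO1)
Why: Negishi zirconium-catalysed carboalumination adds Me and Al syn across the terminal alkyne (E C1=C10) much faster than across the vinyl group, and the derived alanate opens oxirane with retention of alkene geometry.

**Step 4**
Reactants: 6 (3E,6S)-6-[(tert-butyldimethylsilyl)oxy]-4-methylocta-3,7-dien-1-ol
Product: 7 {[(3S,5E)-8-bromo-5-methylocta-1,5-dien-3-yl]oxy}(tert-butyl)dimethylsilane
Conditions: CBr4, PPh3, CH2Cl2, 0 °C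
Reagents that add atoms: carbon tetrabromide (BrC(Br)(Br)Br)
Why: Appel bromination of the primary alcohol is neutral and leaves the silyl ether and both alkenes untouched.

**Step 5**
Reactants: 8 2-(bromomethyl)prop-2-enoic acid
Product: 9 2-(bromomethyl)prop-2-enoyl chloride
Conditions: (COCl)2, DMF (cat.), CH2Cl2, 0 → 23 °C; used crude
Reagents that add atoms: oxalyl chloride (O=C(Cl)C(=O)Cl)
Why: Acid chloride formation by Vilsmeier-type activation does not touch the allylic bromide.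

**Step 6**
Reactants: 7 {[(3S,5E)-8-bromo-5-methylocta-1,5-dien-3-yl]oxy}(tert-butyl)dimethylsilane; 9 2-(bromomethyl)prop-2-enoyl chloride; 10 prop-2-yn-1-ol
Product: 14 (2Z)-2-{(3E,6S)-6-[(tert-butyldimethylsilyl)oxy]-4-methylocta-3,7-dien-1-yl}-4-oxobut-2-en-1-yl 2-(bromomethyl)prop-2-enoate, via Grignard reagent 11 (not isolated), via oxamagnesole 12 (not isolated), via magnesium hemiaminalate 13 (not isolated)
Conditions: Mg turnings, THF, 23 °C; 10 premixed with i-PrMgCl (1.0 equiv), THF, −20 °C, then CuI (10 mol%) and the Grignard solution, −20 → 23 °C; then DMF, −40 → 0 °C; then 9 (2.2 equiv), −40 → 0 °C; cold 1 M HCl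
Reagents that add atoms: N,N-dimethylformamide (CN(C)C=O)
Why: Copper-catalysed anti-carbomagnesiation of the propargyl alkoxide (Duboudin reaction) puts the alkyl group on C4 and magnesium on C5 cis to CH2O in a five-membered chelate, so formylation and O-acylation of the magnesium alkoxide before work-up fix the C4=C5 geometry (C15 cis to C6) and cap O15 before a lactol can form.

**Step 7**
Reactants: 14 (2Z)-2-{(3E,6S)-6-[(tert-butyldimethylsilyl)oxy]-4-methylocta-3,7-dien-1-yl}-4-oxobut-2-en-1-yl 2-(bromomethyl)prop-2-enoate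
Product: 15 (5S,7E,11Z)-3-(bromomethyl)-5-[(tert-butyldimethylsilyl)oxy]-7-methyl-11-(2-oxoethylidene)-1-oxacyclododeca-3,7-dien-2-one (C3=C4 E/Z mixture)
Conditions: second-generation Hoveyda–Grubbs catalyst RuCl2(H2IMes)(=CH-C6H4-2-O-i-Pr) (10 mol%), 1,4-benzoquinone (20 mol%), toluene, 80 °C, 1 mM
Reagents that add atoms: none
Why: Ring-closing olefin metathesis joins the vinyl group at C7 to the 1,1-disubstituted acrylate with loss of ethene, the enal and the trisubstituted C1=C10 alkene being poor partners, and the C7=C11 geometry does not matter because the later allylzinc equilibrates.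

**Step 8**
Reactants: 15 (5S,7E,11Z)-3-(bromomethyl)-5-[(tert-butyldimethylsilyl)oxy]-7-methyl-11-(2-oxoethylidene)-1-oxacyclododeca-3,7-dien-2-one
Product: 18 (3aR,4S,6E,10Z,11aR)-4-[(tert-butyldimethylsilyl)oxy]-10-(hydroxymethyl)-6-methyl-3-methylidene-3a,4,5,8,9,11a-hexahydrocyclodeca[b]furan-2(3H)-one, via allylzinc bromide 16 (not isolated), via bridged hydroxy lactone 17 (not isolated)
Conditions: Zn dust (5 equiv), THF/sat. aq. NH4Cl (4:1), 23 °C, 2 mM; then PPTS (cat.), CH2Cl2, 23 °C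
Reagents that add atoms: none
Why: Proposed new method: zinc inserts into the allylic C13–Br bond and the allylzinc adds through C7 to the C6 aldehyde across the macrolide in a chair transition state (Z-type allyl unit gives syn C6/C7, the aldehyde enters anti to C9 with H8 eclipsing the allyl π-bond, so C6 and C7 are set as in the target), after which the strained eight-membered lactone relaxes by O15→O6 acyl shift and the 12-membered ring contracts to the ten-membered carbocycle with its cis-fused γ-lactone; the closest known reactions are the zinc- or indium-mediated Barbier lactonisation of open-chain 2-(bromomethyl)alk-2-enoates with aldehydes and the Ireland–Claisen and [2,3]-Wittig ring contractions of macrocyclic allylic esters and ethers.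

**Step 9**
Reactants: 18 (3aR,4S,6E,10Z,11aR)-4-[(tert-butyldimethylsilyl)oxy]-10-(hydroxymethyl)-6-methyl-3-methylidene-3a,4,5,8,9,11a-hexahydrocyclodeca[b]furan-2(3H)-one
Product: 19 (3R,3aR,4S,6E,10Z,11aR)-4-[(tert-butyldimethylsilyl)oxy]-10-(hydroxymethyl)-3,6-dimethyl-3a,4,5,8,9,11a-hexahydrocyclodeca[b]furan-2(3H)-one
Conditions: NaBH4, MeOH, 0 °C; then NaOMe (0.2 equiv), 23 °C
Reagents that add atoms: none
Why: Conjugate hydride reduction of the α-methylene lactone and methoxide epimerisation give the thermodynamically preferred 11R epimer (methyl on the convex face, trans to C8), while the silyl ether on O8 blocks translactonisation to the 8,12-olide.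

**Step 10**
Reactants: 19 (3R,3aR,4S,6E,10Z,11aR)-4-[(tert-butyldimethylsilyl)oxy]-10-(hydroxymethyl)-3,6-dimethyl-3a,4,5,8,9,11a-hexahydrocyclodeca[b]furan-2(3H)-one
Product: 20 (3R,3aS,4S,6E,10Z,11aR)-4-hydroxy-10-(hydroxymethyl)-3,6-dimethyl-3a,4,5,8,9,11a-hexahydrocyclodeca[b]furan-2(3H)-one
Conditions: HF·pyridine, pyridine, THF, 0 → 23 °C
Reagents that add atoms: none
Why: Buffered fluoride desilylation frees O8 without base, so no acyl migration occurs.

**Step 11**
Reactants: 20 (3R,3aS,4S,6E,10Z,11aR)-4-hydroxy-10-(hydroxymethyl)-3,6-dimethyl-3a,4,5,8,9,11a-hexahydrocyclodeca[b]furan-2(3H)-one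
Product: 21 (3R,3aS,4S,6E,10Z,11aR)-10-{[(tert-butyldimethylsilyl)oxy]methyl}-4-hydroxy-3,6-dimethyl-3a,4,5,8,9,11a-hexahydrocyclodeca[b]furan-2(3H)-one
Conditions: TBSCl (1.05 equiv), imidazole, CH2Cl2, −20 °C
Reagents that add atoms: tert-butyldimethylsilyl chloride (CC(C)(C)[Si](C)(C)Cl)
Why: Kinetic silylation selects the unhindered primary allylic alcohol over the hindered secondary C8 alcohol.

**Step 12**
Reactants: 22 2-(hydroxymethyl)prop-2-enoic acid
Product: 24 2-{[(tert-butyldimethylsilyl)oxy]methyl}prop-2-enoic acid, via bis-silyl derivative 23 (not isolated)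
Conditions: TBSCl (2.2 equiv), imidazole, DMF, 23 °C; then K2CO3 (0.1 equiv), MeOH/H2O, 0 °C; pH 4 buffer
Reagents that add atoms: tert-butyldimethylsilyl chloride (CC(C)(C)[Si](C)(C)Cl)
Why: Exhaustive silylation followed by selective hydrolysis of the labile silyl ester gives the O-protected acid.

**Step 13**
Reactants: 21 (3R,3aS,4S,6E,10Z,11aR)-10-{[(tert-butyldimethylsilyl)oxy]methyl}-4-hydroxy-3,6-dimethyl-3a,4,5,8,9,11a-hexahydrocyclodeca[b]furan-2(3H)-one; 24 2-{[(tert-butyldimethylsilyl)oxy]methyl}prop-2-enoic acid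
Product: 25 (3R,3aS,4S,6E,10Z,11aR)-10-{[(tert-butyldimethylsilyl)oxy]methyl}-3,6-dimethyl-2-oxo-2,3,3a,4,5,8,9,11a-octahydrocyclodeca[b]furan-4-yl 2-{[(tert-butyldimethylsilyl)oxy]methyl}prop-2-enoate
Conditions: DCC, DMAP (0.2 equiv), CH2Cl2, 0 → 23 °C
Reagents that add atoms: none
Why: Steglich esterification acylates the only free hydroxyl with retention at C8.

**Step 14**
Reactants: 25 (3R,3aS,4S,6E,10Z,11aR)-10-{[(tert-butyldimethylsilyl)oxy]methyl}-3,6-dimethyl-2-oxo-2,3,3a,4,5,8,9,11a-octahydrocyclodeca[b]furan-4-yl 2-{[(tert-butyldimethylsilyl)oxy]methyl}prop-2-enoate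
Product: 26 (3R,3aS,4S,6E,10Z,11aR)-10-(hydroxymethyl)-3,6-dimethyl-2-oxo-2,3,3a,4,5,8,9,11a-octahydrocyclodeca[b]furan-4-yl 2-(hydroxymethyl)prop-2-enoate
Conditions: HF·pyridine, pyridine, THF, 0 → 23 °C
Reagents that add atoms: none
Why: Buffered fluoride desilylation removes both primary silyl ethers and leaves the acrylate, the lactone and the alkenes intact.

**Compound list**

1 | (2R)-2-ethenyloxirane | C=C[C@@H]1CO1 | starting material
2 | (3S)-hex-1-en-5-yn-3-ol | C=C[C@@H](O)CC#C | intermediate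
3 | tert-butyl{[(3S)-hex-1-en-5-yn-3-yl]oxy}dimethylsilane | C=C[C@@H](O[Si](C)(C)C(C)(C)C)CC#C | intermediate
4 | {(1E,4S)-4-[(tert-butyldimethylsilyl)oxy]-2-methylhexa-1,5-dien-1-yl}dimethylalane | C=C[C@@H](O[Si](C)(C)C(C)(C)C)C/C(C)=C/[Al](C)C | intermediate
5 | lithium butyl{(1E,4S)-4-[(tert-butyldimethylsilyl)oxy]-2-methylhexa-1,5-dien-1-yl}dimethylaluminate | [Li+].C=C[C@@H](O[Si](C)(C)C(C)(C)C)C/C(C)=C/[Al-](C)(C)CCCC | intermediate
6 | (3E,6S)-6-[(tert-butyldimethylsilyl)oxy]-4-methylocta-3,7-dien-1-ol | C=C[C@@H](O[Si](C)(C)C(C)(C)C)C/C(C)=C/CCO | intermediate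
7 | {[(3S,5E)-8-bromo-5-methylocta-1,5-dien-3-yl]oxy}(tert-butyl)dimethylsilane | C=C[C@@H](O[Si](C)(C)C(C)(C)C)C/C(C)=C/CCBr | intermediate
8 | 2-(bromomethyl)prop-2-enoic acid | C=C(CBr)C(=O)O | starting material
9 | 2-(bromomethyl)prop-2-enoyl chloride | C=C(CBr)C(=O)Cl | intermediate
10 | prop-2-yn-1-ol | C#CCO | starting material
11 | bromo{(3E,6S)-6-[(tert-butyldimethylsilyl)oxy]-4-methylocta-3,7-dien-1-yl}magnesium | C=C[C@@H](O[Si](C)(C)C(C)(C)C)C/C(C)=C/CC[Mg]Br | intermediate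
12 | 4-{(3E,6S)-6-[(tert-butyldimethylsilyl)oxy]-4-methylocta-3,7-dien-1-yl}-2,5-dihydro-1,2-oxamagnesole | C=C[C@@H](O[Si](C)(C)C(C)(C)C)C/C(C)=C/CCC1=C[Mg]OC1 | intermediate
13 | 4-(dimethylamino)-6-{(3E,6S)-6-[(tert-butyldimethylsilyl)oxy]-4-methylocta-3,7-dien-1-yl}-4,7-dihydro-1,3,2-dioxamagnesepine | C=C[C@@H](O[Si](C)(C)C(C)(C)C)C/C(C)=C/CCC1=CC(N(C)C)O[Mg]OC1 | intermediate
14 | (2Z)-2-{(3E,6S)-6-[(tert-butyldimethylsilyl)oxy]-4-methylocta-3,7-dien-1-yl}-4-oxobut-2-en-1-yl 2-(bromomethyl)prop-2-enoate | C=C[C@@H](O[Si](C)(C)C(C)(C)C)C/C(C)=C/CC/C(COC(=O)C(=C)CBr)=C/C=O | intermediate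
15 | (5S,7E,11Z)-3-(bromomethyl)-5-[(tert-butyldimethylsilyl)oxy]-7-methyl-11-(2-oxoethylidene)-1-oxacyclododeca-3,7-dien-2-one (C3=C4 E/Z mixture) | O=C/C=C1\COC(=O)C(CBr)=C[C@@H](O[Si](C)(C)C(C)(C)C)C/C(C)=C/CC1 | intermediate
16 | bromo{[(5S,7E,11Z)-5-[(tert-butyldimethylsilyl)oxy]-7-methyl-2-oxo-11-(2-oxoethylidene)-1-oxacyclododeca-3,7-dien-3-yl]methyl}zinc | O=C/C=C1\COC(=O)C(C[Zn]Br)=C[C@@H](O[Si](C)(C)C(C)(C)C)C/C(C)=C/CC1 | intermediate
17 | bridged hydroxy lactone: ten-membered carbocycle with free C6 hydroxyl, C12 still esterified to O15 in an eight-membered α-methylene lactone, O8 silylated | CC(C)(C)[Si](C)(C)O[C@H]1C/C(C)=C/CC/C2=C/[C@@H](O)[C@H]1C(=C)C(=O)OC2 | intermediate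
18 | (3aR,4S,6E,10Z,11aR)-4-[(tert-butyldimethylsilyl)oxy]-10-(hydroxymethyl)-6-methyl-3-methylidene-3a,4,5,8,9,11a-hexahydrocyclodeca[b]furan-2(3H)-one | CC(C)(C)[Si](C)(C)O[C@H]1C/C(C)=C/CC/C(CO)=C/[C@H]2OC(=O)C(=C)[C@@H]12 | intermediate
19 | (3R,3aR,4S,6E,10Z,11aR)-4-[(tert-butyldimethylsilyl)oxy]-10-(hydroxymethyl)-3,6-dimethyl-3a,4,5,8,9,11a-hexahydrocyclodeca[b]furan-2(3H)-one | CC(C)(C)[Si](C)(C)O[C@H]1C/C(C)=C/CC/C(CO)=C/[C@H]2OC(=O)[C@H](C)[C@@H]12 | intermediate
20 | (3R,3aS,4S,6E,10Z,11aR)-4-hydroxy-10-(hydroxymethyl)-3,6-dimethyl-3a,4,5,8,9,11a-hexahydrocyclodeca[b]furan-2(3H)-one | O[C@H]1C/C(C)=C/CC/C(CO)=C/[C@H]2OC(=O)[C@H](C)[C@@H]12 | intermediate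
21 | (3R,3aS,4S,6E,10Z,11aR)-10-{[(tert-butyldimethylsilyl)oxy]methyl}-4-hydroxy-3,6-dimethyl-3a,4,5,8,9,11a-hexahydrocyclodeca[b]furan-2(3H)-one | O[C@H]1C/C(C)=C/CC/C(CO[Si](C)(C)C(C)(C)C)=C/[C@H]2OC(=O)[C@H](C)[C@@H]12 | intermediate
22 | 2-(hydroxymethyl)prop-2-enoic acid | C=C(CO)C(=O)O | starting material
23 | tert-butyldimethylsilyl 2-{[(tert-butyldimethylsilyl)oxy]methyl}prop-2-enoate | C=C(CO[Si](C)(C)C(C)(C)C)C(=O)O[Si](C)(C)C(C)(C)C | intermediate
24 | 2-{[(tert-butyldimethylsilyl)oxy]methyl}prop-2-enoic acid | C=C(CO[Si](C)(C)C(C)(C)C)C(=O)O | intermediate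
25 | (3R,3aS,4S,6E,10Z,11aR)-10-{[(tert-butyldimethylsilyl)oxy]methyl}-3,6-dimethyl-2-oxo-2,3,3a,4,5,8,9,11a-octahydrocyclodeca[b]furan-4-yl 2-{[(tert-butyldimethylsilyl)oxy]methyl}prop-2-enoate | C=C(CO[Si](C)(C)C(C)(C)C)C(=O)O[C@H]1C/C(C)=C/CC/C(CO[Si](C)(C)C(C)(C)C)=C/[C@H]2OC(=O)[C@H](C)[C@@H]12 | intermediate
26 | (3R,3aS,4S,6E,10Z,11aR)-10-(hydroxymethyl)-3,6-dimethyl-2-oxo-2,3,3a,4,5,8,9,11a-octahydrocyclodeca[b]furan-4-yl 2-(hydroxymethyl)prop-2-enoate | C=C(CO)C(=O)O[C@H]1C/C(C)=C/CC/C(CO)=C/[C@H]2OC(=O)[C@H](C)[C@@H]12 | target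

**Step count and risks**

Total step count: 14. Longest linear sequence: 12 (steps 1–4, 6–11, 13, 14).

The three steps most likely to fail are 6, 7 and 8.

Step 6 (one-pot carbomagnesiation, formylation and acylation). The fallback sets out from 7 and comes back at 14. The same copper-catalysed carbomagnesiation of 10 is quenched with iodine instead of DMF, giving the (Z)-iodoallyl alcohol F1. Silylation with TESCl and imidazole gives the triethylsilyl ether F2. Iodine–lithium exchange (t-BuLi, Et2O, −78 °C) followed by DMF gives the (Z)-enal F3. The triethylsilyl ether is then converted directly into the ester with 9 and ZnCl2 (cat.) in MeCN at 23 °C, which gives 14 without ever freeing the C15 hydroxyl next to the aldehyde.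

Step 7 (macrocyclic metathesis to a trisubstituted, electron-poor alkene). The fallback sets out from 3 and comes back at 15; it replaces metathesis by carbonyl addition. Ozonolysis of the vinyl group of 3 with NaBH4 work-up gives the primary alcohol F4, which is silylated to the bis-silyl ether F5. Carboalumination with oxirane opening and Appel bromination, as in steps 3 and 4, give the homoallylic alcohol F6 and the bromide F7. The step 6 cascade, run with 2-bromoprop-2-enoyl chloride as capping agent, gives the α-bromoacrylate enal F8. CSA, HC(OMe)3 and MeOH convert the enal into its dimethyl acetal and remove the primary silyl group, giving the hydroxy acetal F9. Dess–Martin oxidation gives the aldehyde F10. Intramolecular Nozaki–Hiyama–Kishi coupling (CrCl2, NiCl2 cat., DMF/THF, 2 mM) closes the 12-membered lactone as the allylic alcohol F11. NBS and Me2S transpose it to the allylic bromide F12, and PPTS in wet acetone unmasks the aldehyde to give 15.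

Step 8 (the proposed ring contraction). The fallback sets out from 7 and comes back at 18; it uses the known open-chain Barbier macrocyclisation. The step 6 cascade is run with TBSCl and imidazole in place of 9, giving the silyl-capped enal F13. Cross-metathesis with methyl 2-(bromomethyl)prop-2-enoate (second-generation Hoveyda–Grubbs catalyst, CH2Cl2, 40 °C) gives the open-chain allylic bromide F14. Zinc-mediated intramolecular Barbier allylation at high dilution (Zn dust, THF/sat. aq. NH4Cl) and acid-catalysed lactonisation, the established way to close germacranolide rings, give the bis-silyl lactone F15. CSA in MeOH at 0 °C removes the primary silyl ether and returns 18.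

**Further compounds**

F1 | step 6 | (2Z)-2-{(3E,6S)-6-[(tert-butyldimethylsilyl)oxy]-4-methylocta-3,7-dien-1-yl}-3-iodoprop-2-en-1-ol | C=C[C@@H](O[Si](C)(C)C(C)(C)C)C/C(C)=C/CC/C(CO)=C/I
F2 | step 6 | triethylsilyl ether of F1 | C=C[C@@H](O[Si](C)(C)C(C)(C)C)C/C(C)=C/CC/C(CO[Si](CC)(CC)CC)=C/I
F3 | step 6 | (2Z,6E,9S)-9-[(tert-butyldimethylsilyl)oxy]-7-methyl-3-{[(triethylsilyl)oxy]methyl}undeca-2,6,10-trienal | C=C[C@@H](O[Si](C)(C)C(C)(C)C)C/C(C)=C/CC/C(CO[Si](CC)(CC)CC)=C/C=O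
F4 | step 7 | (2S)-2-[(tert-butyldimethylsilyl)oxy]pent-4-yn-1-ol | OC[C@@H](O[Si](C)(C)C(C)(C)C)CC#C
F5 | step 7 | (4S)-4,5-bis[(tert-butyldimethylsilyl)oxy]pent-1-yne | CC(C)(C)[Si](C)(C)OC[C@@H](O[Si](C)(C)C(C)(C)C)CC#C
F6 | step 7 | (3E,6S)-6,7-bis[(tert-butyldimethylsilyl)oxy]-4-methylhept-3-en-1-ol | CC(C)(C)[Si](C)(C)OC[C@@H](O[Si](C)(C)C(C)(C)C)C/C(C)=C/CCO
F7 | step 7 | (2S,4E)-7-bromo-1,2-bis[(tert-butyldimethylsilyl)oxy]-4-methylhept-4-ene | CC(C)(C)[Si](C)(C)OC[C@@H](O[Si](C)(C)C(C)(C)C)C/C(C)=C/CCBr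
F8 | step 7 | (2Z)-2-{(3E,6S)-6,7-bis[(tert-butyldimethylsilyl)oxy]-4-methylhept-3-en-1-yl}-4-oxobut-2-en-1-yl 2-bromoprop-2-enoate | CC(C)(C)[Si](C)(C)OC[C@@H](O[Si](C)(C)C(C)(C)C)C/C(C)=C/CC/C(COC(=O)C(Br)=C)=C/C=O
F9 | step 7 | (2Z)-2-{(3E,6S)-6-[(tert-butyldimethylsilyl)oxy]-7-hydroxy-4-methylhept-3-en-1-yl}-4,4-dimethoxybut-2-en-1-yl 2-bromoprop-2-enoate | OC[C@@H](O[Si](C)(C)C(C)(C)C)C/C(C)=C/CC/C(COC(=O)C(Br)=C)=C/C(OC)OC
F10 | step 7 | (2Z)-2-{(3E,6S)-6-[(tert-butyldimethylsilyl)oxy]-4-methyl-7-oxohept-3-en-1-yl}-4,4-dimethoxybut-2-en-1-yl 2-bromoprop-2-enoate | O=C[C@@H](O[Si](C)(C)C(C)(C)C)C/C(C)=C/CC/C(COC(=O)C(Br)=C)=C/C(OC)OC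
F11 | step 7 | (5S,7E,11Z)-5-[(tert-butyldimethylsilyl)oxy]-11-(2,2-dimethoxyethylidene)-4-hydroxy-7-methyl-3-methylidene-1-oxacyclododec-7-en-2-one (C4 epimers) | COC(OC)/C=C1\COC(=O)C(=C)C(O)[C@@H](O[Si](C)(C)C(C)(C)C)C/C(C)=C/CC1
F12 | step 7 | (5S,7E,11Z)-3-(bromomethyl)-5-[(tert-butyldimethylsilyl)oxy]-11-(2,2-dimethoxyethylidene)-7-methyl-1-oxacyclododeca-3,7-dien-2-one | COC(OC)/C=C1\COC(=O)C(CBr)=C[C@@H](O[Si](C)(C)C(C)(C)C)C/C(C)=C/CC1
F13 | step 8 | (2Z,6E,9S)-9-[(tert-butyldimethylsilyl)oxy]-3-{[(tert-butyldimethylsilyl)oxy]methyl}-7-methylundeca-2,6,10-trienal | C=C[C@@H](O[Si](C)(C)C(C)(C)C)C/C(C)=C/CC/C(CO[Si](C)(C)C(C)(C)C)=C/C=O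
F14 | step 8 | methyl (4S,6E,10Z)-2-(bromomethyl)-4-[(tert-butyldimethylsilyl)oxy]-10-{[(tert-butyldimethylsilyl)oxy]methyl}-6-methyl-12-oxododeca-2,6,10-trienoate (C2=C3 E/Z mixture) | COC(=O)C(CBr)=C[C@@H](O[Si](C)(C)C(C)(C)C)C/C(C)=C/CC/C(CO[Si](C)(C)C(C)(C)C)=C/C=O
F15 | step 8 | (3aR,4S,6E,10Z,11aR)-4-[(tert-butyldimethylsilyl)oxy]-10-{[(tert-butyldimethylsilyl)oxy]methyl}-6-methyl-3-methylidene-3a,4,5,8,9,11a-hexahydrocyclodeca[b]furan-2(3H)-one | CC(C)(C)[Si](C)(C)O[C@H]1C/C(C)=C/CC/C(CO[Si](C)(C)C(C)(C)C)=C/[C@H]2OC(=O)C(=C)[C@@H]12
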